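**Retrosynthetic overview**
1. 23 ⇐ 22 (MeMgBr on the side-chain methyl ketone) ⇐ 18 (bridgehead C1 acylation with (2R)-2-methylbutanoyl chloride, then ketal hydrolysis) ⇐ 15 (C3 Michael addition to but-3-en-2-one, ketal masking).
2. 15 ⇐ acyclic ester 11 + diketene in one flask: C5–C9 acylation and C3–C4 Dieckmann closure give ring A first; protonation of the isopropenyl group and C1–C8 closure give ring B second.
3. 11 ⇐ methyl 5-methylhex-4-enoate 9 (Johnson–Claisen) + (S)-lavandulyl triflate 10; (S)-lavandulol 6 ⇐ Evans deconjugative prenylation of a senecioyl oxazolidinone.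
4. Stereocontrol: C7 from the auxiliary; C1 and C5 from C7 in the ring B closure; the acyl stereocentre from (2R)-2-methylbutanoic acid. Locants C1–C9 are those of the bicyclo[3.3.1]nonane core.

Assumptions: (2R)-2-methylbutanoic acid is bought as the single enantiomer; metal enolates and carbanions count as activated forms of the numbered compound and carry no number of their own.

**Step 1**
Reactants: 1 (4S)-4-benzyl-1,3-oxazolidin-2-one; 2 3-methylbut-2-enoyl chloride
Product: 3 (4S)-4-benzyl-3-(3-methylbut-2-enoyl)-1,3-oxazolidin-2-one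
Conditions: n-BuLi, THF, −78 °C; then 2, −78 → 0 °C
Reagents that add atoms: 3-methylbut-2-enoyl chloride (2), CC(C)=CC(Cl)=O
Why: N-acylation of the lithiated oxazolidinone by the acid chloride (attachment of the Evans auxiliary); no new stereocentre.

**Step 2**
Reactants: 3 (4S)-4-benzyl-3-(3-methylbut-2-enoyl)-1,3-oxazolidin-2-one; 4 1-bromo-3-methylbut-2-ene
Product: 5 (4S)-4-benzyl-3-[(2S)-5-methyl-2-(prop-1-en-2-yl)hex-4-enoyl]-1,3-oxazolidin-2-one
Conditions: NaN(SiMe3)2 (1.1 equiv), THF, −78 °C; 4, −78 → −30 °C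
Reagents that add atoms: 1-bromo-3-methylbut-2-ene (4), CC(C)=CCBr
Why: Evans asymmetric alkylation of the chelated sodium dienolate formed by γ-deprotonation, in which prenyl bromide attacks the α-carbon (deconjugative alkylation) on the face opposite the benzyl group and so sets the future C7 centre as (S) in the imide.

**Step 3**
Reactants: 5 (4S)-4-benzyl-3-[(2S)-5-methyl-2-(prop-1-en-2-yl)hex-4-enoyl]-1,3-oxazolidin-2-one
Product: 6 (2S)-5-methyl-2-(prop-1-en-2-yl)hex-4-en-1-ol
Conditions: LiBH4, H2O (1 equiv), Et2O, 0 °C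
Reagents that add atoms: none
Why: Reductive cleavage of the imide by hydride attack at the exocyclic carbonyl gives the primary alcohol under non-basic conditions, so the allylic stereocentre is neither epimerised nor reconjugated.

**Step 4**
Reactants: 7 2-methylbut-3-en-2-ol; 8 1,1,1-trimethoxyethane
Product: 9 methyl 5-methylhex-4-enoate
Conditions: EtCO2H (cat.), 140 °C, MeOH distilled off
Reagents that add atoms: 1,1,1-trimethoxyethane (8), CC(OC)(OC)OC
Why: Johnson–Claisen orthoester rearrangement, in which the ketene acetal of the tertiary allylic alcohol undergoes a [3,3]-sigmatropic shift to the trisubstituted alkene; no stereocentre is formed.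

**Step 5**
Reactants: 9 methyl 5-methylhex-4-enoate; 6 (2S)-5-methyl-2-(prop-1-en-2-yl)hex-4-en-1-ol
Product: 11 methyl (4R)-7-methyl-2-(3-methylbut-2-en-1-yl)-4-(prop-1-en-2-yl)oct-6-enoate, via lavandulyl triflate 10 (not isolated)
Conditions: 6, Tf2O, 2,6-lutidine, CH2Cl2, −78 °C; crude 10 added to 9/LiN(i-Pr)2, THF, −78 → −20 °C
Reagents that add atoms: (2S)-5-methyl-2-(prop-1-en-2-yl)hex-4-en-1-ol (6), CC(C)=CC[C@H](CO)C(C)=C
Why: Primary triflate formation then SN2 alkylation of the ester lithium enolate at low temperature, where substitution outruns E2 on the β-branched electrophile; the lavandulyl centre is untouched (4R only by priority change) and C2 forms as an epimer mixture that is erased in step 6.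

**Step 6**
Reactants: 11 methyl (4R)-7-methyl-2-(3-methylbut-2-en-1-yl)-4-(prop-1-en-2-yl)oct-6-enoate; 12 4-methylideneoxetan-2-one
Product: 15 (1R,5S,7R)-4-hydroxy-8,8-dimethyl-5,7-bis(3-methylbut-2-en-1-yl)bicyclo[3.3.1]non-3-ene-2,9-dione, via dioxo ester 13 (not isolated), via monocyclic trione 14 (not isolated)
Conditions: LiN(i-Pr)2 (1.1 equiv), THF, −78 °C; 12 (1.2 equiv), −78 → −40 °C; LiN(i-Pr)2 (1.3 equiv), −40 → 0 °C; then solvent exchange to HCO2H, 25 → 40 °C
Reagents that add atoms: 4-methylideneoxetan-2-one (12), C=C1CC(=O)O1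
Why: Proposed new method: the ester enolate C-acylates diketene with β-lactone opening to give 13, whose 1,3-diketone dianion closes ring A by Dieckmann attack of the terminal carbon on the ester to give the mirror-symmetric trione 14, and in formic acid the isopropenyl group is protonated to the tertiary C8 cation, which alkylates one of the two equivalent enol carbons through a chair transition state with the C7 prenyl group equatorial, closing ring B and setting C1 and C5 from C7 (O-alkylation is reversible in acid, C-alkylation is not); the closest known reactions are diketene annulation of enolates, Dieckmann cyclisation of 3,5-dioxo esters and formic-acid-mediated cation–enol cyclisation of dearomatised acylphloroglucinols.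

**Step 7**
Reactants: 15 (1R,5S,7R)-4-hydroxy-8,8-dimethyl-5,7-bis(3-methylbut-2-en-1-yl)bicyclo[3.3.1]non-3-ene-2,9-dione; 16 but-3-en-2-one
Product: 18 pyrano-fused methyl ketal (1R,5S,7R; 2-methoxy-2-methyl-3,4-dihydro-2H-pyran fused across C3/C4–O; C2 and C9 ketones free; ketal carbon as epimer mixture), via Michael adduct 17 (not isolated)
Conditions: 16 (1.5 equiv), Et3N (0.2 equiv), MeOH, 25 °C; then camphorsulfonic acid (0.5 equiv), 3 Å molecular sieves, 25 °C
Reagents that add atoms: but-3-en-2-one (16), CC(=O)C=C; methanol, CO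
Why: Base-catalysed Michael addition through C3 (the only enolisable carbon) then acid-catalysed intramolecular ketalisation of the side-chain ketone onto the C4 enol oxygen masks enol and ketone together; the isomer with the ring oxygen on C2 is expected alongside and is returned to the same acidic methanol to re-equilibrate; ring stereocentres are untouched.

**Step 8**
Reactants: 19 (2R)-2-methylbutanoic acid
Product: 20 (2R)-2-methylbutanoyl chloride
Conditions: (COCl)2, DMF (cat.), CH2Cl2, 0 → 25 °C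
Reagents that add atoms: oxalyl chloride, ClC(=O)C(Cl)=O
Why: Acid chloride formation through the Vilsmeier-type chloroiminium catalyst proceeds without enolisation at this temperature, so the (R) centre is retained.

**Step 9**
Reactants: 18 pyrano-fused methyl ketal; 20 (2R)-2-methylbutanoyl chloride
Product: 22 (1S,5S,7R)-4-hydroxy-8,8-dimethyl-1-[(2R)-2-methylbutanoyl]-5,7-bis(3-methylbut-2-en-1-yl)-3-(3-oxobutyl)bicyclo[3.3.1]non-3-ene-2,9-dione, via acylated ketal 21 (not isolated)
Conditions: lithium 2,2,6,6-tetramethylpiperidide (from 2,2,6,6-tetramethylpiperidine + n-BuLi, 1.3 equiv), THF, −78 → −40 °C; 20 (1.5 equiv), −78 °C; then 1 M HCl, THF, 25 °C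
Reagents that add atoms: (2R)-2-methylbutanoyl chloride (20), CC[C@@H](C)C(Cl)=O; water, O
Why: Bridgehead lithiation next to the C2 and C9 carbonyls (the only bridgehead C–H, with C3 blocked) then C-acylation, a sequence precedented for C3-substituted bicyclo[3.3.1]nonanetrione enol ethers; the bridgehead cannot invert, so C1 is acylated with retention (R becomes S only by priority change), the acyl stereocentre comes from 20, and aqueous acid then hydrolyses the ketal.

**Step 10**
Reactants: 22 (1S,5S,7R)-4-hydroxy-8,8-dimethyl-1-[(2R)-2-methylbutanoyl]-5,7-bis(3-methylbut-2-en-1-yl)-3-(3-oxobutyl)bicyclo[3.3.1]non-3-ene-2,9-dione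
Product: 23 (1S,5S,7R)-4-hydroxy-3-(3-hydroxy-3-methylbutyl)-8,8-dimethyl-1-[(2R)-2-methylbutanoyl]-5,7-bis(3-methylbut-2-en-1-yl)bicyclo[3.3.1]non-3-ene-2,9-dione
Conditions: MeMgBr (3 equiv), THF, −78 → 0 °C; aq. NH4Cl
Reagents that add atoms: methylmagnesium bromide, C[Mg]Br
Why: Chemoselective Grignard 1,2-addition, in which the first equivalent turns the enolised 1,3-diketone into an inert magnesium enolate, the C9 and C1-acyl ketones are shielded by quaternary neighbours, and only the unhindered methyl ketone is attacked; no stereocentre is formed or disturbed.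

**Compound list**
1 | (4S)-4-benzyl-1,3-oxazolidin-2-one | O=C1N[C@@H](Cc2ccccc2)CO1 | starting material
2 | 3-methylbut-2-enoyl chloride | CC(C)=CC(Cl)=O | starting material
3 | (4S)-4-benzyl-3-(3-methylbut-2-enoyl)-1,3-oxazolidin-2-one | CC(C)=CC(=O)N1[C@@H](Cc2ccccc2)COC1=O | intermediate
4 | 1-bromo-3-methylbut-2-ene (prenyl bromide) | CC(C)=CCBr | starting material
5 | (4S)-4-benzyl-3-[(2S)-5-methyl-2-(prop-1-en-2-yl)hex-4-enoyl]-1,3-oxazolidin-2-one | CC(C)=CC[C@@H](C(C)=C)C(=O)N1[C@@H](Cc2ccccc2)COC1=O | intermediate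
6 | (2S)-5-methyl-2-(prop-1-en-2-yl)hex-4-en-1-ol, (S)-lavandulol | CC(C)=CC[C@H](CO)C(C)=C | intermediate
7 | 2-methylbut-3-en-2-ol | CC(C)(O)C=C | starting material
8 | 1,1,1-trimethoxyethane (trimethyl orthoacetate) | CC(OC)(OC)OC | starting material
9 | methyl 5-methylhex-4-enoate | COC(=O)CCC=C(C)C | intermediate
10 | (2S)-5-methyl-2-(prop-1-en-2-yl)hex-4-en-1-yl trifluoromethanesulfonate | CC(C)=CC[C@H](COS(=O)(=O)C(F)(F)F)C(C)=C | intermediate (not isolated)
11 | methyl (4R)-7-methyl-2-(3-methylbut-2-en-1-yl)-4-(prop-1-en-2-yl)oct-6-enoate (both C2 epimers) | COC(=O)C(CC=C(C)C)C[C@@H](CC=C(C)C)C(C)=C | intermediate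
12 | 4-methylideneoxetan-2-one (diketene) | C=C1CC(=O)O1 | starting material
13 | methyl 2-(3-methylbut-2-en-1-yl)-2-[(2R)-5-methyl-2-(prop-1-en-2-yl)hex-4-en-1-yl]-3,5-dioxohexanoate (both C2 epimers) | COC(=O)C(CC=C(C)C)(C[C@@H](CC=C(C)C)C(C)=C)C(=O)CC(C)=O | intermediate (not isolated)
14 | 2-(3-methylbut-2-en-1-yl)-2-[(2R)-5-methyl-2-(prop-1-en-2-yl)hex-4-en-1-yl]cyclohexane-1,3,5-trione | O=C1CC(=O)C(CC=C(C)C)(C[C@@H](CC=C(C)C)C(C)=C)C(=O)C1 | intermediate (not isolated)
15 | (1R,5S,7R)-4-hydroxy-8,8-dimethyl-5,7-bis(3-methylbut-2-en-1-yl)bicyclo[3.3.1]non-3-ene-2,9-dione | O=C1C=C(O)[C@]2(CC=C(C)C)C[C@@H](CC=C(C)C)C(C)(C)[C@H]1C2=O | intermediate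
16 | but-3-en-2-one | CC(=O)C=C | starting material
17 | (1R,5S,7R)-4-hydroxy-8,8-dimethyl-5,7-bis(3-methylbut-2-en-1-yl)-3-(3-oxobutyl)bicyclo[3.3.1]non-3-ene-2,9-dione | O=C1C(CCC(C)=O)=C(O)[C@]2(CC=C(C)C)C[C@@H](CC=C(C)C)C(C)(C)[C@H]1C2=O | intermediate (not isolated)
18 | cyclic methyl ketal of 17: 2-methoxy-2-methyl-3,4-dihydro-2H-pyran fused across C3/C4–O of the (1R,5S,7R)-8,8-dimethyl-5,7-bis(3-methylbut-2-en-1-yl)bicyclo[3.3.1]nonane-2,9-dione core (ketal carbon as epimer mixture) | O=C1C3=C(OC(C)(OC)CC3)[C@]2(CC=C(C)C)C[C@@H](CC=C(C)C)C(C)(C)[C@H]1C2=O | intermediate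
19 | (2R)-2-methylbutanoic acid | CC[C@@H](C)C(O)=O | starting material
20 | (2R)-2-methylbutanoyl chloride | CC[C@@H](C)C(Cl)=O | intermediate
21 | C1-[(2R)-2-methylbutanoyl] derivative of 18, (1S,5S,7R) core (ketal carbon as epimer mixture) | CC[C@@H](C)C(=O)[C@]12C(=O)C3=C(OC(C)(OC)CC3)[C@](CC=C(C)C)(C[C@@H](CC=C(C)C)C1(C)C)C2=O | intermediate (not isolated)
22 | (1S,5S,7R)-4-hydroxy-8,8-dimethyl-1-[(2R)-2-methylbutanoyl]-5,7-bis(3-methylbut-2-en-1-yl)-3-(3-oxobutyl)bicyclo[3.3.1]non-3-ene-2,9-dione | CC[C@@H](C)C(=O)[C@]12C(=O)C(CCC(C)=O)=C(O)[C@](CC=C(C)C)(C[C@@H](CC=C(C)C)C1(C)C)C2=O | intermediate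
23 | (1S,5S,7R)-4-hydroxy-3-(3-hydroxy-3-methylbutyl)-8,8-dimethyl-1-[(2R)-2-methylbutanoyl]-5,7-bis(3-methylbut-2-en-1-yl)bicyclo[3.3.1]non-3-ene-2,9-dione | CC[C@@H](C)C(=O)[C@]12C(=O)C(CCC(C)(C)O)=C(O)[C@](CC=C(C)C)(C[C@@H](CC=C(C)C)C1(C)C)C2=O | target

**Step count**
Total steps: 10. Longest linear sequence: 8 (steps 1, 2, 3, 5, 6, 7, 9, 10).

**Steps most likely to fail**

Step 6 (one-pot ring A/ring B closure). Ring A may stop at an O-acylated pyranone. In the acid stage the prenyl groups are protonated about as readily as the isopropenyl group, which opens paths to lavandulyl self-cyclisation and to closure through the C5 prenyl group. The fallback sets out from 11 and comes back at 15, building ring B first and ring A second. Saponification of 11 (LiOH, THF/H2O) gives (4R)-7-methyl-2-(3-methylbut-2-en-1-yl)-4-(prop-1-en-2-yl)oct-6-enoic acid F1. MeLi (2.2 equiv, Et2O, 0 °C) converts it into (5R)-8-methyl-3-(3-methylbut-2-en-1-yl)-5-(prop-1-en-2-yl)non-7-en-2-one F2. Formic acid closes ring B through the methyl-ketone enol, which has no competing enol oxygen, to give (4R)-3,3-dimethyl-4,6-bis(3-methylbut-2-en-1-yl)cyclohexan-1-one F3. Me3SiCl, NaI and Et3N in MeCN give the more substituted silyl enol ether {[(4R)-5,5-dimethyl-2,4-bis(3-methylbut-2-en-1-yl)cyclohex-1-en-1-yl]oxy}trimethylsilane F4. Effenberger annulation with malonyl dichloride (CH2Cl2, −20 °C to 25 °C, then KOH and BnEt3NCl) lays C2–C3–C4 across C1 and C5 on the face that keeps the C7 prenyl group equatorial, and returns 15.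

Step 7 (regiochemistry of the ketal). If the ring oxygen ends up mainly on C2, the C2 carbonyl is masked and C1–H is poorly activated for step 9. The fallback sets out from 17 (isolated by leaving out the acid stage) and comes back at 23, with acylation as the last C–C bond formation. MeMgBr (3 equiv, THF, −78 to 0 °C) gives (1R,5S,7R)-4-hydroxy-3-(3-hydroxy-3-methylbutyl)-8,8-dimethyl-5,7-bis(3-methylbut-2-en-1-yl)bicyclo[3.3.1]non-3-ene-2,9-dione F5. Et3SiOTf and 2,6-lutidine silylate both hydroxyls to give the bis(triethylsilyl) ether of F5 (enol and tertiary oxygen silylated) F6. The silyl group of a 1,3-diketone silyl enol ether shifts rapidly between the two oxygens, so the isomer with the free C2 carbonyl is always available. Lithium 2,2,6,6-tetramethylpiperidide then 20 gives the C1-[(2R)-2-methylbutanoyl] bis(triethylsilyl) ether F7, and HF·pyridine releases 23.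

Step 9 (bridgehead acylation next to the C8 quaternary carbon). The anion may form sluggishly, or it may deprotonate 20 to a ketene, which would lower the yield and erode the acyl stereocentre. The fallback sets out from 18 (and 20) and comes back at 21, replacing direct acylation by halogen–lithium exchange, aldehyde addition and oxidation. Lithium 2,2,6,6-tetramethylpiperidide then I2 gives the C1-iodo derivative of 18 F8. Reduction of 20 with LiAlH(Ot-Bu)3 at −78 °C gives (2R)-2-methylbutanal F9. t-BuLi (2 equiv, −100 °C) on F8 followed by F9 gives the C1-[(2R)-1-hydroxy-2-methylbutyl] derivative of 18 F10 as a carbinol epimer mixture. Dess–Martin periodinane oxidises it to 21, which is hydrolysed as in step 9.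

**Further compounds**
F1 | step 6 | (4R)-7-methyl-2-(3-methylbut-2-en-1-yl)-4-(prop-1-en-2-yl)oct-6-enoic acid (both C2 epimers) | OC(=O)C(CC=C(C)C)C[C@@H](CC=C(C)C)C(C)=C
F2 | step 6 | (5R)-8-methyl-3-(3-methylbut-2-en-1-yl)-5-(prop-1-en-2-yl)non-7-en-2-one (both C3 epimers) | CC(=O)C(CC=C(C)C)C[C@@H](CC=C(C)C)C(C)=C
F3 | step 6 | (4R)-3,3-dimethyl-4,6-bis(3-methylbut-2-en-1-yl)cyclohexan-1-one (both C6 epimers) | O=C1CC(C)(C)[C@H](CC=C(C)C)CC1CC=C(C)C
F4 | step 6 | {[(4R)-5,5-dimethyl-2,4-bis(3-methylbut-2-en-1-yl)cyclohex-1-en-1-yl]oxy}trimethylsilane | C[Si](C)(C)OC1=C(CC=C(C)C)C[C@@H](CC=C(C)C)C(C)(C)C1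
F5 | step 7 | (1R,5S,7R)-4-hydroxy-3-(3-hydroxy-3-methylbutyl)-8,8-dimethyl-5,7-bis(3-methylbut-2-en-1-yl)bicyclo[3.3.1]non-3-ene-2,9-dione | O=C1C(CCC(C)(C)O)=C(O)[C@]2(CC=C(C)C)C[C@@H](CC=C(C)C)C(C)(C)[C@H]1C2=O
F6 | step 7 | (1R,5S,7R)-8,8-dimethyl-5,7-bis(3-methylbut-2-en-1-yl)-3-{3-methyl-3-[(triethylsilyl)oxy]butyl}-4-[(triethylsilyl)oxy]bicyclo[3.3.1]non-3-ene-2,9-dione | O=C1C(CCC(C)(C)O[Si](CC)(CC)CC)=C(O[Si](CC)(CC)CC)[C@]2(CC=C(C)C)C[C@@H](CC=C(C)C)C(C)(C)[C@H]1C2=O
F7 | step 7 | (1S,5S,7R)-8,8-dimethyl-1-[(2R)-2-methylbutanoyl]-5,7-bis(3-methylbut-2-en-1-yl)-3-{3-methyl-3-[(triethylsilyl)oxy]butyl}-4-[(triethylsilyl)oxy]bicyclo[3.3.1]non-3-ene-2,9-dione | CC[C@@H](C)C(=O)[C@]12C(=O)C(CCC(C)(C)O[Si](CC)(CC)CC)=C(O[Si](CC)(CC)CC)[C@](CC=C(C)C)(C[C@@H](CC=C(C)C)C1(C)C)C2=O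
F8 | step 9 | C1-iodo derivative of 18, (1S,5S,7R) core (ketal carbon as epimer mixture) | O=C1C3=C(OC(C)(OC)CC3)[C@]2(CC=C(C)C)C[C@@H](CC=C(C)C)C(C)(C)[C@@]1(I)C2=O
F9 | step 9 | (2R)-2-methylbutanal | CC[C@@H](C)C=O
F10 | step 9 | C1-[(2R)-1-hydroxy-2-methylbutyl] derivative of 18, (1S,5S,7R) core (carbinol and ketal carbons as epimer mixtures) | O=C1C3=C(OC(C)(OC)CC3)[C@]2(CC=C(C)C)C[C@@H](CC=C(C)C)C(C)(C)[C@@]1(C(O)[C@H](C)CC)C2=O
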